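The numbers in the tables come from a simulation on assumed constants.

Friday's run stopped short. In this kinetic resolution its left-handed substrate sat near 37.2% over the last three readings, and Tuesday's, with 1.50 times the loading, sat near 32.9%. Friday's right-handed readings stayed between 49.5% and 50.5%.

| flask | left-handed substrate | right-handed substrate | partner | free catalyst | remark | time |
|---|---|---|---|---|---|---|
| Friday's | 0.053 M | 0.053 M | 0.80 equiv | 0.18 mol% | run made earlier |  |
| Tuesday's | 0.053 M | 0.053 M | 0.80 equiv | 0.27 mol% | run made earlier |  |
| flask | 0.053 M | 0.053 M | 0.800 equiv | 0.36 mol% |  | 20 min |

- Friday's (time / min: left-handed substrate / %, right-handed substrate / %): 2.00: 44.3, 50.5; 6.00: 39.7, 49.5; 12.0: 36.6, 49.6; 15.0: 38.0, 50.3; 25.0: 37.0, 49.6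
- Tuesday's (time / min: left-handed substrate / %, right-handed substrate / %): 5.00: 36.4, 49.8; 10.0: 34.1, 49.9; 15.0: 32.8, 50.0; 20.0: 33.9, 49.6; 25.0: 32.0, 49.9

(readings scatter by 0.5 percentage points)

- free catalyst is single-handed; left-handed substrate and right-handed substrate are mirror images of each other, charged as a racemate, each of them at the stated concentration
- steps thought possible: free catalyst + left-handed substrate <-> catalyst intermediate A; free catalyst + right-handed substrate <-> catalyst intermediate B; partner + catalyst intermediate A -> free catalyst + left-handed product; partner + catalyst intermediate B -> free catalyst + right-handed product; partner + free catalyst -> spent catalyst A; 2 partner -> self-condensation product; free catalyst -> spent catalyst B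
- an excess is the difference of the two amounts in percent of their sum
- an excess is below zero if the other one leads

1. part of the left-handed substrate and right-handed substrate charged together that has reacted at 20 min
2. excess of left-handed product over right-handed product in the product at 20 min
3. excess of right-handed substrate over left-handed substrate among what is left of the two at 20 min

I took the logarithm of the charged share over the plateau and divided it by the loading, counted in Friday's loadings:

Friday: ln(0.5 / 37.2%) / 1 = 0.296

Tuesday: ln(0.5 / 32.9%) / 1.50 = 0.279

I call this number the reach: the logarithmic fall of the left-handed substrate per Friday's loading, at 0.80 equiv of partner. The new flask holds twice Friday's loading, so each run gives its own plateau for it: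

from Friday: 27.7%

from Tuesday: 28.6%

The two ways part by 0.90 percentage points, while a mean of three readings carries 0.29 points. Friday's reach is larger than Tuesday's and has to be stretched further, so I took Friday's way as the one that cheats and committed to Tuesday's. With the right-handed substrate held at its charge, that gave 21.4% reacted and a substrate excess of 27.2%. The left-handed reading from 15.0 min on is the one to watch.

The forecast gave 22.1% reacted, a product excess of 98.2% and a substrate excess of 27.9%, the first and last a little above mine, holding that the left-handed substrate “stalls because the catalyst dies, not because anything runs out”.

The flask gave 20.1% reacted, a product excess of 97.8% and a substrate excess of 24.7%.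

    free catalyst + left-handed substrate ⇌ catalyst intermediate A (K = 128 /M, k = 3350 /M/s)
    free catalyst + right-handed substrate ⇌ catalyst intermediate B (K = 6.60 /M, k = 1650 /M/s)
    partner + catalyst intermediate A → free catalyst + left-handed product (k = 28.1 /M/s)
    partner + catalyst intermediate B → free catalyst + right-handed product (k = 4.68 /M/s)
    partner + free catalyst → spent catalyst A (k = 0.0826 /M/s)
    2 partner → self-condensation product (k = 0.0889 /M/s)
    free catalyst → spent catalyst B (k = 0.00987 /s)

At 20.0 min the flask held 30.1% left-handed substrate against my 28.6%, a reach of 0.254, lower than Tuesday's. The neighbouring flask with 0.480 equiv of partner has the same loading, so Tuesday's reach, carried over from 0.80 equiv of partner, gives 28.6% for it again. It held 35.5% left-handed substrate, a reach of 0.172, with 14.7% reacted. Of its partner, 3.9% of the charge was left at the end.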